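**Target:** CNP0201108.2, (2E,6E,9S,12Z)-15-(furan-3-yl)-12-(methoxycarbonyl)-6-methyl-2-(4-methylpent-3-en-1-yl)-9-(prop-1-en-2-yl)pentadeca-2,6,12-trienoic acid. It has one stereocenter (S) and three stereodefined trisubstituted alkenes.

## Retrosynthetic overview

1. Target ⇐ allyl ester 27 (deallylation) ⇐ E-selective Wittig reaction of aldehyde 23 with the stabilised ylide 26 (acid-side enoate).
2. 23 ⇐ amide 21 ⇐ Eschenmoser–Claisen rearrangement of allylic alcohol 18 (sets the central E alkene) ⇐ aldehyde 16 + isopropenyl Grignard reagent.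
3. 16 ⇐ bromide 14 ⇐ Z-selective Wittig reaction of α-keto ester 6 with the furylpropyl ylide 13 (ester-side enoate).
4. 6 ⇐ catalytic asymmetric conjugate ene reaction of 5-bromo-2-methylpent-2-ene with methyl 2-oxobut-3-enoate; this single step creates the stereocenter, the isopropenyl group and the keto ester arm.
5. No ring is formed; the furan ring is carried in from 3-bromofuran.

Which antipode of the step 2 catalyst gives the (5S) product is to be established in the first run.

## Route

Step 1
Reactants: 1 dimethyl oxalate; 2 vinylmagnesium bromide (CH2=CHMgBr)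
Product: 4 methyl 2-oxobut-3-enoate, via magnesium hemiketal 3 (not isolated)
Conditions: 2 added to 1 (1.5 equiv), THF/Et2O, −78 °C; then 1 M HCl, −78 °C; bulb-to-bulb distillation, kept as a cold CH2Cl2 solution and used at once
Reagents that add atoms: none
Why: Nucleophilic acyl substitution of an oxalate ester by a Grignard reagent: at −78 °C the chelated hemiketal 3 does not collapse, so only one vinyl group adds and the keto ester appears only on acidic quench; no stereocenter is formed.

Step 2
Reactants: 4 methyl 2-oxobut-3-enoate; 5 5-bromo-2-methylpent-2-ene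
Product: 6 methyl (5S)-5-(2-bromoethyl)-6-methyl-2-oxohept-6-enoate
Conditions: 5 (2 equiv), IDPi Brønsted acid [imidodiphosphorimidate built from 3,3′-bis(3,5-bis(trifluoromethyl)phenyl)-BINOL, N-triflyl groups on phosphorus] (5 mol %, enantiomer required for the 5S configuration), CH2Cl2, −78 °C; Et3N quench at −78 °C
Reagents that add atoms: none
Why: Proposed new method: a catalytic enantioselective intermolecular conjugate ene reaction; the confined chiral acid protonates or hydrogen-bonds the 1,2-dicarbonyl unit of 4 and so makes its terminal CH2 (C4) strongly electrophilic, alkene 5 attacks it through its less substituted carbon C3 (positive charge builds on the CMe2 carbon) while a hydrogen of one geminal methyl group shifts to C3 of 4 in a six-membered transition state, which gives the isopropenyl group regiospecifically, and the catalyst pocket exposes only the Si face of C3 of 5, which gives the (S) center; the closest known reaction types are Lewis-acid-promoted ene reactions of trisubstituted alkenes with vinyl ketones and acrylates, chiral Brønsted-acid-catalysed carbonyl-ene reactions and IDPi-catalysed additions of unactivated alkenes to activated carbonyl compounds.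

Step 3
Reactants: 7 3-bromofuran; 8 oxetane
Product: 10 3-(furan-3-yl)propan-1-ol, via 3-furyllithium 9 (not isolated)
Conditions: n-BuLi, THF, −78 °C; then 8, BF3·OEt2, −78 °C; then sat. aq. NH4Cl
Reagents that add atoms: none
Why: Bromine–lithium exchange followed by Lewis-acid-assisted SN2 opening of oxetane by the organolithium; the temperature is held at −78 °C so that 9 does not isomerise to the 2-lithio isomer; no stereocenter.

Step 4
Reactants: 10 3-(furan-3-yl)propan-1-ol
Product: 11 3-(3-iodopropyl)furan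
Conditions: I2, PPh3, imidazole, CH2Cl2, 0 °C to 25 °C
Reagents that add atoms: iodine, II
Why: Appel-type iodination (Garegg–Samuelsson conditions): the alcohol is activated on phosphorus and displaced by iodide in an SN2 step; the buffered medium spares the furan.

Step 5
Reactants: 11 3-(3-iodopropyl)furan
Product: 12 [3-(furan-3-yl)propyl]triphenylphosphonium iodide
Conditions: PPh3, MeCN, 80 °C
Reagents that add atoms: triphenylphosphine, c1ccc(cc1)P(c1ccccc1)c1ccccc1
Why: SN2 quaternisation of triphenylphosphine by a primary iodide (phosphonium salt formation).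

Step 6
Reactants: 6 methyl (5S)-5-(2-bromoethyl)-6-methyl-2-oxohept-6-enoate; 12 [3-(furan-3-yl)propyl]triphenylphosphonium iodide
Product: 14 methyl (2Z,5S)-5-(2-bromoethyl)-2-[3-(furan-3-yl)propylidene]-6-methylhept-6-enoate, via phosphorus ylide 13 (not isolated)
Conditions: 12 (1.3 equiv), NaN(SiMe3)2, THF, −78 to 0 °C; then 6, −78 to −20 °C
Reagents that add atoms: none
Why: Wittig reaction of a lithium-free non-stabilised ylide with an α-keto ester under kinetic control: as with α-alkoxy ketones, the ylide substituent is expected to end up cis to the polar ester group, giving the (Z)-enoate; the ketone reacts far faster than the ester or the primary bromide, and the stereocenter is not α to a carbonyl and is untouched.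

Step 7
Reactants: 14 methyl (2Z,5S)-5-(2-bromoethyl)-2-[3-(furan-3-yl)propylidene]-6-methylhept-6-enoate
Product: 16 methyl (2Z,5S)-2-[3-(furan-3-yl)propylidene]-6-methyl-5-(2-oxoethyl)hept-6-enoate, via alkoxyammonium bromide 15 (not isolated)
Conditions: Me3NO (anhydrous, 4 equiv), DMSO, 25 °C
Reagents that add atoms: trimethylamine N-oxide, C[N+](C)(C)[O-]
Why: Ganem (N-oxide) variant of the Kornblum oxidation: SN2 displacement of the primary bromide by the N-oxide oxygen gives 15, which loses trimethylamine by elimination to the aldehyde; the neutral conditions leave ester, furan and the β-stereocenter intact.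

Step 8
Reactants: 16 methyl (2Z,5S)-2-[3-(furan-3-yl)propylidene]-6-methyl-5-(2-oxoethyl)hept-6-enoate; 17 isopropenylmagnesium bromide (CH2=C(CH3)MgBr)
Product: 18 methyl (2Z,5S)-2-[3-(furan-3-yl)propylidene]-5-(2-hydroxy-3-methylbut-3-en-1-yl)-6-methylhept-6-enoate (both carbinol epimers)
Conditions: 17 (1.2 equiv), THF, −78 °C; then sat. aq. NH4Cl
Reagents that add atoms: none
Why: Grignard 1,2-addition: at −78 °C the aldehyde reacts much faster than the hindered conjugated ester; the new carbinol center forms without control, which does not matter because it is consumed in step 9.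

Step 9
Reactants: 18 methyl (2Z,5S)-2-[3-(furan-3-yl)propylidene]-5-(2-hydroxy-3-methylbut-3-en-1-yl)-6-methylhept-6-enoate; 19 1,1-dimethoxy-N,N-dimethylethan-1-amine
Product: 21 methyl (2Z,5S,7E)-11-(dimethylamino)-2-[3-(furan-3-yl)propylidene]-8-methyl-11-oxo-5-(prop-1-en-2-yl)undec-7-enoate, via ketene N,O-acetal 20 (not isolated)
Conditions: 19 (5 equiv), toluene, 110 °C, MeOH distilled off
Reagents that add atoms: none
Why: Eschenmoser–Claisen rearrangement: alcohol exchange and loss of methanol give 20, whose chair [3,3] transition state keeps the large carbinol substituent equatorial (away from the NMe2 group), so the trisubstituted alkene forms with E geometry; the carbinol center disappears and C5 is not involved.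

Step 10
Reactants: 21 methyl (2Z,5S,7E)-11-(dimethylamino)-2-[3-(furan-3-yl)propylidene]-8-methyl-11-oxo-5-(prop-1-en-2-yl)undec-7-enoate
Product: 23 methyl (2Z,5S,7E)-2-[3-(furan-3-yl)propylidene]-8-methyl-11-oxo-5-(prop-1-en-2-yl)undec-7-enoate, via zirconium hemiaminal 22 (not isolated)
Conditions: Cp2Zr(H)Cl (1.6 equiv), THF, 25 °C, 20 min; then H2O, silica gel
Reagents that add atoms: none
Why: Amide-selective hydrozirconation (Georg reduction): Cp2Zr(H)Cl adds across the amide C=O to give 22, which is not reduced further and releases the aldehyde on hydrolysis; the ester, the furan and the hindered alkenes react far more slowly.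

Step 11
Reactants: 24 allyl (triphenyl-λ5-phosphanylidene)acetate; 5 5-bromo-2-methylpent-2-ene
Product: 26 allyl 6-methyl-2-(triphenyl-λ5-phosphanylidene)hept-5-enoate, via phosphonium bromide 25 (not isolated)
Conditions: NaI (10 mol %), MeCN, 80 °C; then 1 M NaOH, CH2Cl2, 0 °C
Reagents that add atoms: none
Why: C-alkylation of a stabilised ylide by a primary bromide (iodide catalysis) gives salt 25, which cold aqueous NaOH deprotonates to the α-substituted stabilised ylide without ester hydrolysis.

Step 12
Reactants: 23 methyl (2Z,5S,7E)-2-[3-(furan-3-yl)propylidene]-8-methyl-11-oxo-5-(prop-1-en-2-yl)undec-7-enoate; 26 allyl 6-methyl-2-(triphenyl-λ5-phosphanylidene)hept-5-enoate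
Product: 27 prop-2-en-1-yl (2E,6E,9S,12Z)-15-(furan-3-yl)-12-(methoxycarbonyl)-6-methyl-2-(4-methylpent-3-en-1-yl)-9-(prop-1-en-2-yl)pentadeca-2,6,12-trienoate
Conditions: 26 (1.5 equiv), toluene, 90 °C
Reagents that add atoms: none
Why: Wittig reaction of an α-substituted stabilised ylide: reversible addition under thermodynamic control gives the (E)-enoate (chain trans to the ester group); no stereocenter is touched.

Step 13
Reactants: 27 prop-2-en-1-yl (2E,6E,9S,12Z)-15-(furan-3-yl)-12-(methoxycarbonyl)-6-methyl-2-(4-methylpent-3-en-1-yl)-9-(prop-1-en-2-yl)pentadeca-2,6,12-trienoate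
Product: 28 (2E,6E,9S,12Z)-15-(furan-3-yl)-12-(methoxycarbonyl)-6-methyl-2-(4-methylpent-3-en-1-yl)-9-(prop-1-en-2-yl)pentadeca-2,6,12-trienoic acid
Conditions: Pd(PPh3)4 (5 mol %), morpholine (5 equiv), THF, 25 °C; then pH 4 buffer
Reagents that add atoms: none
Why: Tsuji–Trost deallylation: zerovalent palladium ionises the allyl ester to a π-allyl complex that morpholine traps, which frees the acid without touching the methyl ester, the alkenes, the furan or the stereocenter.

## Compound list

1 | dimethyl oxalate | COC(=O)C(=O)OC | starting material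
2 | vinylmagnesium bromide (CH2=CHMgBr) | C=C[Mg]Br | starting material
3 | methyl 2-[(bromomagnesio)oxy]-2-methoxybut-3-enoate (magnesium hemiketal) | C=CC(OC)(O[Mg]Br)C(=O)OC | intermediate
4 | methyl 2-oxobut-3-enoate | C=CC(=O)C(=O)OC | intermediate
5 | 5-bromo-2-methylpent-2-ene | CC(C)=CCCBr | starting material
6 | methyl (5S)-5-(2-bromoethyl)-6-methyl-2-oxohept-6-enoate | C=C(C)[C@H](CCBr)CCC(=O)C(=O)OC | intermediate
7 | 3-bromofuran | Brc1ccoc1 | starting material
8 | oxetane | C1COC1 | starting material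
9 | 3-furyllithium | [Li]c1ccoc1 | intermediate
10 | 3-(furan-3-yl)propan-1-ol | OCCCc1ccoc1 | intermediate
11 | 3-(3-iodopropyl)furan | ICCCc1ccoc1 | intermediate
12 | [3-(furan-3-yl)propyl]triphenylphosphonium iodide | [I-].c1ccc(cc1)[P+](CCCc1ccoc1)(c1ccccc1)c1ccccc1 | intermediate
13 | [3-(furan-3-yl)propylidene]triphenyl-λ5-phosphane (phosphorus ylide) | c1ccc(cc1)P(=CCCc1ccoc1)(c1ccccc1)c1ccccc1 | intermediate
14 | methyl (2Z,5S)-5-(2-bromoethyl)-2-[3-(furan-3-yl)propylidene]-6-methylhept-6-enoate | C=C(C)[C@H](CCBr)CC/C(=C/CCc1ccoc1)C(=O)OC | intermediate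
15 | methyl (2Z,5S)-2-[3-(furan-3-yl)propylidene]-6-methyl-5-{2-[(trimethylammonio)oxy]ethyl}hept-6-enoate bromide (alkoxyammonium bromide) | [Br-].C=C(C)[C@H](CCO[N+](C)(C)C)CC/C(=C/CCc1ccoc1)C(=O)OC | intermediate
16 | methyl (2Z,5S)-2-[3-(furan-3-yl)propylidene]-6-methyl-5-(2-oxoethyl)hept-6-enoate | C=C(C)[C@H](CC=O)CC/C(=C/CCc1ccoc1)C(=O)OC | intermediate
17 | isopropenylmagnesium bromide (CH2=C(CH3)MgBr) | C=C(C)[Mg]Br | starting material
18 | methyl (2Z,5S)-2-[3-(furan-3-yl)propylidene]-5-(2-hydroxy-3-methylbut-3-en-1-yl)-6-methylhept-6-enoate (both carbinol epimers) | C=C(C)[C@H](CC(O)C(C)=C)CC/C(=C/CCc1ccoc1)C(=O)OC | intermediate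
19 | 1,1-dimethoxy-N,N-dimethylethan-1-amine (N,N-dimethylacetamide dimethyl acetal) | CC(OC)(OC)N(C)C | starting material
20 | methyl (2Z,5S)-5-(2-{[1-(dimethylamino)ethenyl]oxy}-3-methylbut-3-en-1-yl)-2-[3-(furan-3-yl)propylidene]-6-methylhept-6-enoate (ketene N,O-acetal) | C=C(C)[C@H](CC(OC(=C)N(C)C)C(C)=C)CC/C(=C/CCc1ccoc1)C(=O)OC | intermediate
21 | methyl (2Z,5S,7E)-11-(dimethylamino)-2-[3-(furan-3-yl)propylidene]-8-methyl-11-oxo-5-(prop-1-en-2-yl)undec-7-enoate | C=C(C)[C@H](C/C=C(\C)CCC(=O)N(C)C)CC/C(=C/CCc1ccoc1)C(=O)OC | intermediate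
22 | methyl (2Z,5S,7E)-11-{[chlorobis(cyclopentadienyl)zirconio]oxy}-11-(dimethylamino)-2-[3-(furan-3-yl)propylidene]-8-methyl-5-(prop-1-en-2-yl)undec-7-enoate (zirconium hemiaminal R–CH(NMe2)–OZr(Cl)Cp2) | C=C(C)[C@H](C/C=C(\C)CCC(O[Zr](Cl)(C1C=CC=C1)C1C=CC=C1)N(C)C)CC/C(=C/CCc1ccoc1)C(=O)OC | intermediate
23 | methyl (2Z,5S,7E)-2-[3-(furan-3-yl)propylidene]-8-methyl-11-oxo-5-(prop-1-en-2-yl)undec-7-enoate | C=C(C)[C@H](C/C=C(\C)CCC=O)CC/C(=C/CCc1ccoc1)C(=O)OC | intermediate
24 | allyl (triphenyl-λ5-phosphanylidene)acetate | C=CCOC(=O)C=P(c1ccccc1)(c1ccccc1)c1ccccc1 | starting material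
25 | [6-methyl-1-oxo-1-(prop-2-en-1-yloxy)hept-5-en-2-yl]triphenylphosphonium bromide | [Br-].C=CCOC(=O)C(CCC=C(C)C)[P+](c1ccccc1)(c1ccccc1)c1ccccc1 | intermediate
26 | allyl 6-methyl-2-(triphenyl-λ5-phosphanylidene)hept-5-enoate | C=CCOC(=O)C(CCC=C(C)C)=P(c1ccccc1)(c1ccccc1)c1ccccc1 | intermediate
27 | prop-2-en-1-yl (2E,6E,9S,12Z)-15-(furan-3-yl)-12-(methoxycarbonyl)-6-methyl-2-(4-methylpent-3-en-1-yl)-9-(prop-1-en-2-yl)pentadeca-2,6,12-trienoate | C=C(C)[C@H](C/C=C(\C)CC/C=C(\CCC=C(C)C)C(=O)OCC=C)CC/C(=C/CCc1ccoc1)C(=O)OC | intermediate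
28 | (2E,6E,9S,12Z)-15-(furan-3-yl)-12-(methoxycarbonyl)-6-methyl-2-(4-methylpent-3-en-1-yl)-9-(prop-1-en-2-yl)pentadeca-2,6,12-trienoic acid (CNP0201108.2) | C=C(C)[C@H](C/C=C(\C)CC/C=C(\CCC=C(C)C)C(=O)O)CC/C(=C/CCc1ccoc1)C(=O)OC | target

## Step count and risks

Total step count: 13.
Longest linear sequence: 10 steps (steps 3, 4, 5, 6, 7, 8, 9, 10, 12, 13, from 3-bromofuran 7 to 28).

**Step 2 (the new ene reaction) is the most likely to fail.**
- The tertiary cation–enol pair can close to a dihydropyran (hetero-Diels–Alder product) instead of transferring hydrogen.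
- The acid can trigger an intramolecular carbonyl-ene cyclisation of 6 (its keto group attacked by its own isopropenyl group, six-membered ring).
- The isopropenyl group of 6 can react with a second molecule of 4.
- The enantioselectivity is untested.
- Controls in the main route: −78 °C, excess 5, amine quench while cold, and immediate use of 6.

Fallback with known chemistry, setting out from alcohol 10 and coming back at aldehyde 16: Dess–Martin oxidation of 10 gives 3-(furan-3-yl)propanal F1. Commercial methyl bis(2,2,2-trifluoroethyl)phosphonoacetate is alkylated with 4-bromobut-1-ene (NaH, DMSO) to methyl 2-[bis(2,2,2-trifluoroethoxy)phosphoryl]hex-5-enoate F2. Still–Gennari olefination of F2 with F1 (KN(SiMe3)2, 18-crown-6, THF, −78 °C) gives methyl (2Z)-2-(but-3-en-1-yl)-5-(furan-3-yl)pent-2-enoate F3. Cross-metathesis of F3 with N-methoxy-N-methylacrylamide (second-generation Hoveyda–Grubbs catalyst, CH2Cl2, 40 °C) gives methyl (2Z)-5-(furan-3-yl)-2-{(3E)-5-[methoxy(methyl)amino]-5-oxopent-3-en-1-yl}pent-2-enoate F4. Rhodium-catalysed asymmetric 1,4-addition of potassium isopropenyltrifluoroborate ([Rh(cod)Cl]2, the BINAP antipode that gives the S center, toluene/H2O, 100 °C) then sets the stereocenter in methyl (2Z,5S)-2-[3-(furan-3-yl)propylidene]-5-{2-[methoxy(methyl)amino]-2-oxoethyl}-6-methylhept-6-enoate F5. Reduction of the Weinreb amide with Cp2Zr(H)Cl (THF, 25 °C) gives 16, and the route continues at step 8.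

**Step 6 (Z-selective Wittig reaction on the α-keto ester).** The basic ylide can enolise 6, and the Z:E ratio may be modest.

Fallback setting out from keto ester 6 and coming back at 14: NaBH4 (MeOH, −40 °C) reduces the ketone to methyl (5S)-5-(2-bromoethyl)-2-hydroxy-6-methylhept-6-enoate F6. CBr4/PPh3 converts it to methyl (5S)-2-bromo-5-(2-bromoethyl)-6-methylhept-6-enoate F7. Michaelis–Becker substitution at the activated α-position with diphenyl phosphite (Et3N, CH2Cl2) gives the Ando-type phosphonate methyl (5S)-5-(2-bromoethyl)-2-(diphenoxyphosphoryl)-6-methylhept-6-enoate F8. Z-selective Horner–Wadsworth–Emmons reaction of F8 with 3-(furan-3-yl)propanal F1 (made from 10 as above; NaH, THF, −78 °C, anion formed in the presence of the aldehyde so that it does not alkylate the primary bromide) gives 14.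

**Step 7 (direct oxidation of the primary bromide).** Displacement by the N-oxide may be slow, and elimination to the vinyl compound can compete.

Fallback setting out from bromide 14 and coming back at aldehyde 16: KOAc (18-crown-6, DMF, 60 °C) gives methyl (2Z,5S)-5-[2-(acetyloxy)ethyl]-2-[3-(furan-3-yl)propylidene]-6-methylhept-6-enoate F9. K2CO3 in MeOH gives methyl (2Z,5S)-2-[3-(furan-3-yl)propylidene]-5-(2-hydroxyethyl)-6-methylhept-6-enoate F10. Dess–Martin periodinane (NaHCO3, CH2Cl2) gives 16.

## Further compounds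

F1 | step 2 | 3-(furan-3-yl)propanal | O=CCCc1ccoc1
F2 | step 2 | methyl 2-[bis(2,2,2-trifluoroethoxy)phosphoryl]hex-5-enoate | C=CCCC(C(=O)OC)P(=O)(OCC(F)(F)F)OCC(F)(F)F
F3 | step 2 | methyl (2Z)-2-(but-3-en-1-yl)-5-(furan-3-yl)pent-2-enoate | C=CCC/C(=C/CCc1ccoc1)C(=O)OC
F4 | step 2 | methyl (2Z)-5-(furan-3-yl)-2-{(3E)-5-[methoxy(methyl)amino]-5-oxopent-3-en-1-yl}pent-2-enoate | CON(C)C(=O)/C=C/CC/C(=C/CCc1ccoc1)C(=O)OC
F5 | step 2 | methyl (2Z,5S)-2-[3-(furan-3-yl)propylidene]-5-{2-[methoxy(methyl)amino]-2-oxoethyl}-6-methylhept-6-enoate | C=C(C)[C@H](CC(=O)N(C)OC)CC/C(=C/CCc1ccoc1)C(=O)OC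
F6 | step 6 | methyl (5S)-5-(2-bromoethyl)-2-hydroxy-6-methylhept-6-enoate | C=C(C)[C@H](CCBr)CCC(O)C(=O)OC
F7 | step 6 | methyl (5S)-2-bromo-5-(2-bromoethyl)-6-methylhept-6-enoate | C=C(C)[C@H](CCBr)CCC(Br)C(=O)OC
F8 | step 6 | methyl (5S)-5-(2-bromoethyl)-2-(diphenoxyphosphoryl)-6-methylhept-6-enoate | C=C(C)[C@H](CCBr)CCC(C(=O)OC)P(=O)(Oc1ccccc1)Oc1ccccc1
F9 | step 7 | methyl (2Z,5S)-5-[2-(acetyloxy)ethyl]-2-[3-(furan-3-yl)propylidene]-6-methylhept-6-enoate | C=C(C)[C@H](CCOC(C)=O)CC/C(=C/CCc1ccoc1)C(=O)OC
F10 | step 7 | methyl (2Z,5S)-2-[3-(furan-3-yl)propylidene]-5-(2-hydroxyethyl)-6-methylhept-6-enoate | C=C(C)[C@H](CCO)CC/C(=C/CCc1ccoc1)C(=O)OC
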